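A small charge of J, 1.10 equiv on G at 0.10 M, goes into this flask, and both earlier runs had more.

in all of them: G 0.10 M
- midnight: J 1.5 equiv; run made earlier
- dawn: J 2.4 equiv; run made earlier
- flask: J 1.10 equiv; time 6.0 h

- midnight (time / h: G / %, E / %): 0.200: 97, 0; 0.500: 92, 7; 1.00: 82, 19; 1.50: 74, 21; 2.00: 67, 28; 3.00: 55, 35; 4.00: 48, 42
- dawn (time / h: G / %, E / %): 0.500: 86, 13; 1.00: 75, 23; 1.50: 65, 35; 2.00: 54, 42; 2.50: 48, 49; 3.00: 39, 49; 4.00: 30, 63

(each reading ± 2 percentage points)



1. part of the G gone at 6.0 h
2. the E standing at 6.0 h, as a percentage of the G charged
3. amount of E if the flask were left three thousand times as long, in percent of the G charged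

In the first instants G and J meet and E appears, and G goes faster with more J: at 0.500 h the dawn run keeps 86% of its G against 92% at midnight. So I work with the fraction of G left and not with the E made. At 4.00 h, minus the natural log of that fraction, divided by the equivalents of J and the hours, reads 0.122 h⁻¹ at midnight and 0.125 h⁻¹ at dawn, each per equivalent of J, with a mean of 0.124 h⁻¹. I call this mean the fade, minus the natural log of the fraction of G left, per equivalent of J charged and per hour; it is a pseudo-first-order constant with J counted as charged.

At the last midnight reading, at 4.00 h, G and E together read 90.0%, which points to something unseen; at the last dawn reading they read 93.0%.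

For the end of this flask, at 6.0 h, later than any reading, the fade leaves 44.2% of G, so 55.8% is gone. The midnight run turned 80.8% of its lost G into E, which gives me 45.1% of E here. For the very long wait I commit to no number.

The forecast says 52% gone, 42% of E and 71% after the very long wait, on the ground of “a side loss of G that does not need J”. Its G gone stands below mine.

    G + X → L (k = 4.60 × 10⁻⁴ L mol⁻¹ s⁻¹)
    G → Z (k = 6.20 × 10⁻⁸ s⁻¹)
    G + J ⇌ E + X (K = 23.0, k = 3.50 × 10⁻⁴ L mol⁻¹ s⁻¹)

The flask gives 56.7% gone, 43.8% of E and 50.0% after the very long wait, so the forecast holds within its margin on the first two and stands 21 percentage points high on the last. The fade left 44.2% of G against 43.3% here, and for the neighbour flask with 4.40 equiv of J it leaves 3.79% against 3.82%. At 6.00 h in this flask, G goes to E and X, counting the forward step by itself, 1.6 times as fast as it goes with X to L. By 60.0 h this flask holds 64.3% of E and 34.5% of L.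

The readings are simulated for substances that don't exist; noise was put on by code.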